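**Plan**
1. Numbering used below (elemane type): ring C5–C10; C10 carries C14 (methyl) and the C1=C2 vinyl group; C9 carries OAc; C8–O and C7–C11 form the trans-fused lactone (C12 carbonyl, C13 methylene); C6 carries the angelate; C5 carries C4(=C3H2)–C15HO; β is the ring face of C14.
2. Retrosynthesis: first the C15 aldehyde (from the alcohol), the C11=C13 methylene (masked as CH2NMe2) and the C6 angelate are removed; C6–OH is inverted through the C6 ketone; then C5–C6 (ring closure), C4–C5, C9–C10 and C6–C7 are cut, back to (R)-5-(hydroxymethyl)furan-2(5H)-one.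
3. Enabling feature: C6(O)–C5–C4(=C3H2) is a homoallylic alcohol whose alkene is exocyclic to ring C5–C10. C5 is therefore the γ-carbon of a 2-substituted allyl metal (C3–C4–C5), and C6 is an aldehyde carbon held four atoms away (C7–C8–C9–C10) on the lactone.
4. Forward order: lactone ring (chiral pool), C6 attached at C7, C9–C10 bond with the quaternary carbon, the C3–C4–C15 allyl unit at C5, cyclohexane by C5–C6 closure, then C6 inversion, angelate, enal, methylene.
5. Stereochemistry: C8 from the chiral pool; C7 by anti radical addition; C9 (Felkin–Anh) and C10 ((Z)-boronate geometry) in one chair transition state; C5 in the ring-closing chair (allyl unit equatorial); C6 by equatorial hydride delivery to the ketone, anti to axial C14; angelate geometry from angelic acid.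

Key step: step 15

Assumption: (R)-5-(hydroxymethyl)furan-2(5H)-one (8), the enantiomer of the ribonolactone-derived butenolide, is taken as a purchasable chiral-pool compound.

**Route**

Step 1
Reactants: 1 prop-2-yn-1-ol
Product: 2 (Z)-3-iodo-2-methylprop-2-en-1-ol
Conditions: MeMgBr, CuI (cat.), THF, −10 °C to rt; then I2, −10 °C
Reagents that add atoms: methylmagnesium bromide (C[Mg]Br); iodine ([I][I])
Why: Copper-catalysed anti-carbomagnesiation of the propargylic magnesium alkoxide puts methyl on C2 and magnesium on C3 cis to the CH2O group (chelate), and iodinolysis with retention should give the (Z)-iodide.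

Step 2
Reactants: 2 (Z)-3-iodo-2-methylprop-2-en-1-ol
Product: 3 (Z)-triethyl[(3-iodo-2-methylprop-2-en-1-yl)oxy]silane
Conditions: Et3SiCl, imidazole, CH2Cl2, 0 °C
Reagents that add atoms: chlorotriethylsilane (CC[Si](Cl)(CC)CC)
Why: Routine silylation of a primary alcohol; the triethylsilyl group is chosen because step 11 later oxidises it off directly.

Step 3
Reactants: 3 (Z)-alkenyl iodide
Product: 5 (Z)-triethyl{[2-methyl-4-(4,4,5,5-tetramethyl-1,3,2-dioxaborolan-2-yl)but-2-en-1-yl]oxy}silane, via alkenyllithium 4 (not isolated)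
Conditions: t-BuLi (2 equiv), Et2O, −78 °C; then ClCH2B(pin), −78 °C to rt
Reagents that add atoms: 2-(chloromethyl)-4,4,5,5-tetramethyl-1,3,2-dioxaborolane (ClCB1OC(C)(C)C(C)(C)O1)
Why: Iodine–lithium exchange with retention gives 4, whose boron ate complex undergoes a Matteson-type 1,2-migration with loss of chloride, so the allylboronate keeps CH2B cis to CH2OSiEt3.

Step 4
Reactants: 6 2-bromoprop-2-en-1-ol
Product: 7 [(2-bromoprop-2-en-1-yl)oxy](tert-butyl)diphenylsilane
Conditions: t-BuPh2SiCl, imidazole, DMF, rt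
Reagents that add atoms: tert-butyl(chloro)diphenylsilane (CC(C)(C)[Si](Cl)(c1ccccc1)c1ccccc1)
Why: Routine silylation; the acid-stable tert-butyldiphenylsilyl ether has to survive the acetal hydrolysis of step 14.

Step 5
Reactants: 8 (R)-5-(hydroxymethyl)furan-2(5H)-one
Product: 9 (R)-5-[(triethylsilyloxy)methyl]furan-2(5H)-one
Conditions: Et3SiCl, imidazole, CH2Cl2, 0 °C
Reagents that add atoms: chlorotriethylsilane (CC[Si](Cl)(CC)CC)
Why: Routine silylation of the chiral-pool butenolide, whose stereocentre becomes C8 of the target.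

Step 6
Reactants: 9 silylated butenolide
Product: 10 (4R,5R)-4-(1,3-dioxolan-2-yl)-5-[(triethylsilyloxy)methyl]dihydrofuran-2(3H)-one
Conditions: 1,3-dioxolane (solvent), Ph2CO (cat.), hν (350 nm), rt
Reagents that add atoms: 1,3-dioxolane (C1COCO1)
Why: Benzophenone-sensitised hydrogen abstraction gives the 1,3-dioxolan-2-yl radical, which adds to the β-carbon of the butenolide anti to the C5 substituent (radical conjugate addition), setting C7 trans to C8 and delivering C6 as a masked aldehyde.

Step 7
Reactants: 10 trans-lactone acetal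
Product: 11 (3S,4R,5R)-3-[(dimethylamino)methyl]-4-(1,3-dioxolan-2-yl)-5-[(triethylsilyloxy)methyl]dihydrofuran-2(3H)-one
Conditions: LiN(i-Pr)2, THF, −78 °C; then [Me2N=CH2]I, −78 °C to 0 °C
Reagents that add atoms: N,N-dimethylmethylideneammonium iodide (C=[N+](C)C.[I-])
Why: Kinetic deprotonation α to the lactone carbonyl and Mannich alkylation anti to the C4 substituent installs C13 as an amine-masked exo-methylene that is inert to the later hydride and organometallic steps.

Step 8
Reactants: 11 Mannich base
Product: 12 (2R,3R,4S)-4-[(dimethylamino)methyl]-3-(1,3-dioxolan-2-yl)-5-oxotetrahydrofuran-2-carbaldehyde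
Conditions: (COCl)2, DMSO, CH2Cl2, −78 to −30 °C; then Et3N, −78 °C to rt
Reagents that add atoms: none
Why: Swern conditions cleave a primary triethylsilyl ether and oxidise the resulting alkoxysulfonium ion in one operation, giving the C9 aldehyde without a separate deprotection.

Step 9
Reactants: 12 lactone aldehyde; 5 (Z)-allylboronate
Product: 14 homoallylic alcohol (C9 hydroxyl; C10 bearing methyl; vinyl; CH2OSiEt3), via O-boryl ether 13 (not isolated)
Conditions: toluene, 40 °C; aq. NaHCO3 work-up
Reagents that add atoms: none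
Why: Allylboration through a chair Zimmerman–Traxler transition state forms C9–C10 at the γ-carbon, the (Z)-boronate placing CH2OSiEt3 axial and CH3 equatorial so that C10 is fixed relative to C9, while Felkin–Anh attack anti to the ring C8–O bond sets C9 (8,9-anti).

Step 10
Reactants: 14 homoallylic alcohol
Product: 15 C9 acetate
Conditions: Ac2O, DMAP, pyridine, 40 °C
Reagents that add atoms: acetic anhydride (CC(=O)OC(C)=O)
Why: DMAP-catalysed acetylation installs the C9 acetate of the target at the point where C9–OH is the only free hydroxyl.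

Step 11
Reactants: 15 C9 acetate
Product: 16 C5 aldehyde (formyl group on C10)
Conditions: (COCl)2, DMSO, CH2Cl2, −78 to −30 °C; then Et3N, −78 °C to rt
Reagents that add atoms: none
Why: The same oxidative desilylation as in step 8 turns the neopentyl silyl ether into a non-enolisable aldehyde, which can neither epimerise nor eliminate the β-acetate.

Step 12
Reactants: 16 C5 aldehyde; 7 2-bromoallyl silyl ether
Product: 17 C5 allylic alcohol (both C5 epimers) with C4(=C3H2)–C15H2OSi(t-Bu)Ph2
Conditions: CrCl2, NiCl2 (cat.), DMF, rt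
Reagents that add atoms: none
Why: Nozaki–Hiyama–Kishi coupling adds the alkenyl bromide to the aldehyde only, leaving lactone and acetate untouched; the C5 carbinol configuration is irrelevant because step 15 erases it.

Step 13
Reactants: 17 C5 allylic alcohol
Product: 18 C5,C9-diacetate
Conditions: Ac2O, DMAP, Et3N, CH2Cl2, rt
Reagents that add atoms: acetic anhydride (CC(=O)OC(C)=O)
Why: Acetylation makes the allylic leaving group needed for ionisation by palladium; an anhydride is used rather than a chloroformate so that the tertiary amine is not dealkylated.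

Step 14
Reactants: 18 diacetate acetal
Product: 19 C6 aldehyde (open-chain precursor of the ring closure)
Conditions: 1 M aq. HCl, THF, 40 °C; NaHCO3 work-up
Reagents that add atoms: water (O)
Why: Aqueous acid hydrolyses the 1,3-dioxolane while the amine is protected as its ammonium salt and the silyl ether, both acetates and the lactone survive; the all-trans substitution of the lactone keeps C7 from epimerising.

Step 15
Reactants: 19 C6 aldehyde with C5 allylic acetate
Product: 21 6α-hydroxy cyclohexane (5β-allyl unit; trans-fused lactone), via σ-allylindium species 20 (not isolated)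
Conditions: Pd(PPh3)4 (cat.), InI, THF, rt, high dilution
Reagents that add atoms: none
Why: Zerovalent palladium ionises the allylic acetate of either C5 epimer of 19 to one π-allyl complex, which InI reduces to the σ-allylindium 20 (metal on C3, C4=C5 geometry free to equilibrate); 20 adds through its γ-carbon C5 to the C6 aldehyde, and the C4=C3 exo-methylene emerges by allylic transposition. The closest known reaction type is the palladium-catalysed, indium-mediated umpolung (Barbier-type) allylation of aldehydes with allylic acetates, used here intramolecularly. The cyclohexane C5–C10 closes in a 6-exo-trig mode on the carbonyl, since γ-attack gives the six-membered ring and α-attack would need an eight-membered one. C5 is controlled by a chair Zimmerman–Traxler array fused trans to the forming ring chair, whose conformation is locked by the trans-fused lactone (C7 and C8 substituents equatorial), so the allyl unit sits equatorial (β) at C5; the aldehyde oxygen is equatorial too, giving the 6α-alcohol (trans to C5) that steps 16 and 17 invert. The step needs chemoselectivity for the aldehyde over the lactone and acetate carbonyls, which organoindium reagents provide, and ring closure ahead of intermolecular allylation, which high dilution secures; any 6β-epimer 23 formed converges with 21 at ketone 22.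

Step 16
Reactants: 21 6α-alcohol
Product: 22 C6 ketone
Conditions: Dess–Martin periodinane, NaHCO3, CH2Cl2, 0 °C
Reagents that add atoms: none
Why: Buffered Dess–Martin oxidation gives the ketone under non-basic conditions, so C5 and C7 should not epimerise and the C4=C3 double bond should stay out of conjugation.

Step 17
Reactants: 22 C6 ketone
Product: 23 6β-alcohol (axial)
Conditions: LiBH(s-Bu)3 (L-Selectride), THF, −78 °C; AcOH quench at −78 °C
Reagents that add atoms: none
Why: The bulky hydride attacks along the equatorial trajectory from the α-face because the axial approach is blocked by the syn-axial C14 methyl group, which should give the axial 6β-alcohol (substrate-controlled ketone reduction); the cold acidic quench keeps the C6 alkoxide from translactonising onto C12.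

Step 18
Reactants: 23 6β-alcohol
Product: 24 6β-angelate
Conditions: angelic acid, 2,4,6-trichlorobenzoyl chloride, Et3N, toluene, rt; then 23, 80 °C
Reagents that add atoms: angelic acid, (Z)-2-methylbut-2-enoic acid (C/C=C(/C)C(=O)O)
Why: Yamaguchi-type mixed-anhydride esterification acylates the hindered axial alcohol without a nucleophilic catalyst, conditions under which the (Z)-geometry of the angeloyl group should be retained.

Step 19
Reactants: 24 silyl ether angelate
Product: 25 C15 allylic alcohol
Conditions: HF·pyridine, pyridine, THF, 0 °C to rt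
Reagents that add atoms: none
Why: Buffered fluoride cleaves the primary allylic silyl ether without touching the acetate, the angelate or the lactone.

Step 20
Reactants: 25 C15 allylic alcohol
Product: 26 C15 enal (13-dimethylamino adduct of the target)
Conditions: MnO2, CH2Cl2, rt
Reagents that add atoms: none
Why: MnO2 oxidises only the primary allylic alcohol, giving the 2-substituted acrolein.

Step 21
Reactants: 26 amino enal
Product: 28 CNP0228039.1 (target), via trimethylammonium iodide 27 (not isolated)
Conditions: MeI, MeOH, rt; then aq. NaHCO3, rt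
Reagents that add atoms: none
Why: Exhaustive N-methylation gives 27, and mild base then triggers E1cB (Hofmann-type) loss of trimethylamine, unveiling the C11=C13 exo-methylene in the last and mildest step.

**Compound list**
1 | prop-2-yn-1-ol | C#CCO | starting material
2 | (Z)-3-iodo-2-methylprop-2-en-1-ol | OC/C(C)=C\I | intermediate
3 | (Z)-triethyl[(3-iodo-2-methylprop-2-en-1-yl)oxy]silane | CC[Si](CC)(CC)OC/C(C)=C\I | intermediate
4 | (Z)-[2-methyl-3-(triethylsilyloxy)prop-1-en-1-yl]lithium, Li cis to CH2OSiEt3 (not isolated) | CC[Si](CC)(CC)OC/C(C)=C\[Li] | intermediate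
5 | (Z)-triethyl{[2-methyl-4-(4,4,5,5-tetramethyl-1,3,2-dioxaborolan-2-yl)but-2-en-1-yl]oxy}silane, CH2B cis to CH2OSiEt3 | CC[Si](CC)(CC)OC/C(C)=C\CB1OC(C)(C)C(C)(C)O1 | intermediate
6 | 2-bromoprop-2-en-1-ol | C=C(Br)CO | starting material
7 | [(2-bromoprop-2-en-1-yl)oxy](tert-butyl)diphenylsilane | C=C(Br)CO[Si](c1ccccc1)(c1ccccc1)C(C)(C)C | intermediate
8 | (R)-5-(hydroxymethyl)furan-2(5H)-one | OC[C@@H]1OC(=O)C=C1 | starting material
9 | (R)-5-[(triethylsilyloxy)methyl]furan-2(5H)-one | CC[Si](CC)(CC)OC[C@@H]1OC(=O)C=C1 | intermediate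
10 | (4R,5R)-4-(1,3-dioxolan-2-yl)-5-[(triethylsilyloxy)methyl]dihydrofuran-2(3H)-one (4,5-trans) | CC[Si](CC)(CC)OC[C@@H]1OC(=O)C[C@H]1C1OCCO1 | intermediate
11 | (3S,4R,5R)-3-[(dimethylamino)methyl]-4-(1,3-dioxolan-2-yl)-5-[(triethylsilyloxy)methyl]dihydrofuran-2(3H)-one (all-trans) | CC[Si](CC)(CC)OC[C@@H]1OC(=O)[C@H](CN(C)C)[C@H]1C1OCCO1 | intermediate
12 | (2R,3R,4S)-4-[(dimethylamino)methyl]-3-(1,3-dioxolan-2-yl)-5-oxotetrahydrofuran-2-carbaldehyde | O=C[C@@H]1OC(=O)[C@H](CN(C)C)[C@H]1C1OCCO1 | intermediate
13 | O-pinacolboryl ether of 14, boron on the C9 oxygen (not isolated) | C=C[C@](CO[Si](CC)(CC)CC)(C)[C@H](OB1OC(C)(C)C(C)(C)O1)[C@@H]1OC(=O)[C@H](CN(C)C)[C@H]1C1OCCO1 | intermediate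
14 | (3S,4R,5R)-3-[(dimethylamino)methyl]-4-(1,3-dioxolan-2-yl)-5-{(1S,2S)-1-hydroxy-2-methyl-2-[(triethylsilyloxy)methyl]but-3-en-1-yl}dihydrofuran-2(3H)-one | C=C[C@](CO[Si](CC)(CC)CC)(C)[C@H](O)[C@@H]1OC(=O)[C@H](CN(C)C)[C@H]1C1OCCO1 | intermediate
15 | C9 acetate of 14 | C=C[C@](CO[Si](CC)(CC)CC)(C)[C@H](OC(C)=O)[C@@H]1OC(=O)[C@H](CN(C)C)[C@H]1C1OCCO1 | intermediate
16 | C5 aldehyde: as 15 with CHO in place of CH2OSiEt3 on C10 | C=C[C@](C=O)(C)[C@H](OC(C)=O)[C@@H]1OC(=O)[C@H](CN(C)C)[C@H]1C1OCCO1 | intermediate
17 | C5 allylic alcohol (both C5 epimers): C5H(OH)–C4(=C3H2)–C15H2OSi(t-Bu)Ph2 attached to C10 of the C9-acetoxy lactone acetal | C=C[C@](C(O)C(=C)CO[Si](c1ccccc1)(c1ccccc1)C(C)(C)C)(C)[C@H](OC(C)=O)[C@@H]1OC(=O)[C@H](CN(C)C)[C@H]1C1OCCO1 | intermediate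
18 | C5,C9-diacetate of 17 | C=C[C@](C(OC(C)=O)C(=C)CO[Si](c1ccccc1)(c1ccccc1)C(C)(C)C)(C)[C@H](OC(C)=O)[C@@H]1OC(=O)[C@H](CN(C)C)[C@H]1C1OCCO1 | intermediate
19 | C6 aldehyde: as 18 with CHO in place of the dioxolane on C7 | C=C[C@](C(OC(C)=O)C(=C)CO[Si](c1ccccc1)(c1ccccc1)C(C)(C)C)(C)[C@H](OC(C)=O)[C@@H]1OC(=O)[C@H](CN(C)C)[C@H]1C=O | intermediate
20 | σ-allylindium acetate iodide, In on C3, C4=C5 geometry mobile (not isolated) | C=C[C@](C=C(CO[Si](c1ccccc1)(c1ccccc1)C(C)(C)C)C[In](I)OC(C)=O)(C)[C@H](OC(C)=O)[C@@H]1OC(=O)[C@H](CN(C)C)[C@H]1C=O | intermediate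
21 | cyclised 6α-alcohol: 9α-acetoxy, 10β-methyl, 10α-vinyl, 8α,12-olide (7β-C11, trans-fused), 11-CH2NMe2 (11β-H), 5β-[3-(tert-butyldiphenylsilyloxy)prop-1-en-2-yl] | C=C[C@]1(C)[C@H](OC(C)=O)[C@@H]2OC(=O)[C@H](CN(C)C)[C@H]2[C@H](O)[C@H]1C(=C)CO[Si](c1ccccc1)(c1ccccc1)C(C)(C)C | intermediate
22 | C6 ketone of 21 | C=C[C@]1(C)[C@H](OC(C)=O)[C@@H]2OC(=O)[C@H](CN(C)C)[C@H]2C(=O)[C@H]1C(=C)CO[Si](c1ccccc1)(c1ccccc1)C(C)(C)C | intermediate
23 | 6β-alcohol (C6 epimer of 21, hydroxyl axial) | C=C[C@]1(C)[C@H](OC(C)=O)[C@@H]2OC(=O)[C@H](CN(C)C)[C@H]2[C@@H](O)[C@H]1C(=C)CO[Si](c1ccccc1)(c1ccccc1)C(C)(C)C | intermediate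
24 | 6β-angelate of 23 | C=C[C@]1(C)[C@H](OC(C)=O)[C@@H]2OC(=O)[C@H](CN(C)C)[C@H]2[C@@H](OC(=O)/C(C)=C\C)[C@H]1C(=C)CO[Si](c1ccccc1)(c1ccccc1)C(C)(C)C | intermediate
25 | C15 allylic alcohol (desilylated 24) | C=C[C@]1(C)[C@H](OC(C)=O)[C@@H]2OC(=O)[C@H](CN(C)C)[C@H]2[C@@H](OC(=O)/C(C)=C\C)[C@H]1C(=C)CO | intermediate
26 | C15 enal, 13-(dimethylamino)-11,13-dihydro form of the target | C=C[C@]1(C)[C@H](OC(C)=O)[C@@H]2OC(=O)[C@H](CN(C)C)[C@H]2[C@@H](OC(=O)/C(C)=C\C)[C@H]1C(=C)C=O | intermediate
27 | trimethylammonium iodide of 26 (not isolated) | C=C[C@]1(C)[C@H](OC(C)=O)[C@@H]2OC(=O)[C@H](C[N+](C)(C)C)[C@H]2[C@@H](OC(=O)/C(C)=C\C)[C@H]1C(=C)C=O.[I-] | intermediate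
28 | CNP0228039.1: 9α-acetoxy-6β-angeloyloxy-15-oxo-elema-1,3,11(13)-trien-8α,12-olide | C=C[C@]1(C)[C@H](OC(C)=O)[C@@H]2OC(=O)C(=C)[C@H]2[C@@H](OC(=O)/C(C)=C\C)[C@H]1C(=C)C=O | target

**Step count and risks**
Total: 21 steps. Longest linear sequence: 17 steps (steps 5 to 21, from 8).

Step 15 (ring closure). The allylindium may be protonated before it closes, or closure may pass through a boat or an axial-allyl chair and erode the selectivity at C5. Fallback: set out from 17. Hydrolysis of the dioxolane (1 M aq. HCl, THF) would give the hydroxy aldehyde F1. MsCl, LiCl and 2,4,6-collidine in DMF would convert the hindered secondary allylic alcohol, with allylic transposition, into the primary allylic chloride F2 (double-bond geometry immaterial). CrCl2 and LiI in THF at high dilution would then close the ring by an intramolecular Nozaki–Hiyama allylation, whose equilibrating allylchromium reagent should react through the same all-equatorial chair. The route is rejoined at 21.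

Step 17 (ketone reduction). Hydride may be delivered along the axial trajectory and return 21, the C6 alkoxide may translactonise onto C12, or enolisation may move the C4=C3 double bond into conjugation. Fallback: set out from 18. Miyaura-type borylation (Pd2(dba)3 cat., B2pin2, DMSO, 50 °C) would give the allylboronate F3, from which the (E)-isomer (CH2B cis to C10) is separated. 1 M aq. HCl in THF would free the aldehyde F4. As a configurationally fixed allylboronate, F4 should cyclise through a cis-fused chair (boron-bound oxygen axial, allyl unit equatorial) to the borate F5, which loses boron in the same acidic medium. This gives the 6β-alcohol directly, and the ketone is never made. The route is rejoined at 23.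

Step 18 (angeloylation). Acylation of the axial C6 hydroxyl, which is syn-axial to C14, may be slow, so that Z-to-E isomerisation of the activated acyl group (tiglate formation) and base-induced translactonisation compete. Fallback: set out from 23. DCC/DMAP esterification with 2-[bis(2,2,2-trifluoroethoxy)phosphoryl]propanoic acid would give the phosphonate ester F6. Still–Gennari olefination with acetaldehyde (KN(SiMe3)2, 18-crown-6, THF, −78 °C) would then build the (Z)-2-methylbut-2-enoate in place. The route is rejoined at 24.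

**Further compounds**
F1 | step 15 | hydroxy aldehyde: 17 with CHO in place of the dioxolane | C=C[C@](C(O)C(=C)CO[Si](c1ccccc1)(c1ccccc1)C(C)(C)C)(C)[C@H](OC(C)=O)[C@@H]1OC(=O)[C@H](CN(C)C)[C@H]1C=O
F2 | step 15 | primary allylic chloride: C10–C5H=C4(CH2Cl)–C15H2OSi(t-Bu)Ph2, C6 aldehyde | C=C[C@](C=C(CCl)CO[Si](c1ccccc1)(c1ccccc1)C(C)(C)C)(C)[C@H](OC(C)=O)[C@@H]1OC(=O)[C@H](CN(C)C)[C@H]1C=O
F3 | step 17 | (E)-allylboronate: C10–C5H=C4(CH2Bpin)–C15H2OSi(t-Bu)Ph2 with CH2B cis to C10, dioxolane at C6 | C=C[C@](/C=C(/CO[Si](c1ccccc1)(c1ccccc1)C(C)(C)C)CB1OC(C)(C)C(C)(C)O1)(C)[C@H](OC(C)=O)[C@@H]1OC(=O)[C@H](CN(C)C)[C@H]1C1OCCO1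
F4 | step 17 | aldehyde of F3 (dioxolane hydrolysed, not isolated) | C=C[C@](/C=C(/CO[Si](c1ccccc1)(c1ccccc1)C(C)(C)C)CB1OC(C)(C)C(C)(C)O1)(C)[C@H](OC(C)=O)[C@@H]1OC(=O)[C@H](CN(C)C)[C@H]1C=O
F5 | step 17 | O-pinacolboryl ether of 23 (not isolated) | C=C[C@]1(C)[C@H](OC(C)=O)[C@@H]2OC(=O)[C@H](CN(C)C)[C@H]2[C@@H](OB3OC(C)(C)C(C)(C)O3)[C@H]1C(=C)CO[Si](c1ccccc1)(c1ccccc1)C(C)(C)C
F6 | step 18 | 6β-{2-[bis(2,2,2-trifluoroethoxy)phosphoryl]propanoate} of 23 | C=C[C@]1(C)[C@H](OC(C)=O)[C@@H]2OC(=O)[C@H](CN(C)C)[C@H]2[C@@H](OC(=O)C(C)P(=O)(OCC(F)(F)F)OCC(F)(F)F)[C@H]1C(=C)CO[Si](c1ccccc1)(c1ccccc1)C(C)(C)C
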